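**Plan**

- Numbering follows the tridecanoate chain: C1 is the ester carbon, the ring is O1–O2–C3–C4–C5 (O1 on C5), C7 is the side-chain CH(CH3) and C13 is benzylic. Retrosynthetic cuts, in order: the ester O–CH3 and the C1 oxidation level; the C–H of the C5 methyl (back to CH2–HgOAc); O1–C5 of the 1,2-dioxolane; O2–C3 (hydroperoxide from a 2,2-disubstituted oxetane); C1–C2 (ylide ring expansion of an oxirane); C4–C5 (alkenyl Grignard on a glycidyl tosylate); C10–C11 (cross-metathesis).
- Enabling feature: C5 is a fully substituted ring carbon 1,3 to the peroxy carbon C3, and its methyl group is the reduced CH2 terminus of a C5 methylidene. O1–C5 can therefore be closed by Markovnikov addition of the C3–OOH group across that alkene.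
- Forward: the C5–C13 chain is built first (steps 1–5) and joined to the C2–C4 unit at C4–C5 (step 7). C1 is inserted as the oxirane grows to an oxetane (step 8), and H2O2 opens the oxetane (step 9). The dioxolane, the only ring of the target, closes in step 10; demercuration, oxidation at C1 and esterification finish the route.
- Stereochemistry: C7 comes from (R)-citronellol. C3 comes from (R)-2-methylglycidol, carried with retention into the (S)-oxetane and inverted once in the perhydrolysis. C5 is set in the ring closure under weak 1,3-induction from C3, and its epimer is removed by chromatography.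

Key step: step 10

Remark (assumption): (R)-citronellol and (R)-2-methylglycidol are taken as single enantiomers; any minor enantiomer would appear only as a further diastereomer, to be removed in the chromatography after step 11.

**Route**

Step 1
Reactants: 1 (R)-citronellol; 2 4-phenylbut-1-ene
Product: 3 (3R)-3-methyl-9-phenylnon-6-en-1-ol (E/Z mixture)
Conditions: second-generation Hoveyda–Grubbs catalyst (3 mol%), 2 (3 equiv), CH2Cl2, 40 °C, argon sweep
Reagents that add atoms: none
Why: Olefin cross-metathesis swaps the isopropylidene end of 1 for the 3-phenylpropylidene unit of 2, driven by loss of volatile isobutene, and leaves the free alcohol and the remote stereocentre (the later C7) untouched.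

Step 2
Reactants: 3 (3R)-3-methyl-9-phenylnon-6-en-1-ol
Product: 4 (3R)-3-methyl-9-phenylnonan-1-ol
Conditions: H2 (1 atm), Pd/C (5 wt%), EtOAc, rt
Reagents that add atoms: none
Why: Heterogeneous catalytic hydrogenation saturates the unhindered disubstituted alkene, which makes its E/Z ratio irrelevant, under conditions that spare the arene and do not reach the stereocentre.

Step 3
Reactants: 4 (3R)-3-methyl-9-phenylnonan-1-ol
Product: 5 (3R)-3-methyl-9-phenylnonanal
Conditions: TEMPO (10 mol%), PhI(OAc)2 (1.1 equiv), CH2Cl2, rt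
Reagents that add atoms: none
Why: Oxoammonium (TEMPO) oxidation of a primary alcohol stops at the aldehyde in the absence of water and cannot epimerise the β-stereocentre.

Step 4
Reactants: 5 (3R)-3-methyl-9-phenylnonanal
Product: 6 (4R)-4-methyl-10-phenyldec-1-yne
Conditions: dimethyl (1-diazo-2-oxopropyl)phosphonate, K2CO3, MeOH, 0 °C → rt
Reagents that add atoms: dimethyl (1-diazo-2-oxopropyl)phosphonate, COP(=O)(OC)C(=[N+]=[N-])C(C)=O
Why: Ohira–Bestmann (Seyferth–Gilbert) homologation converts the aldehyde into the terminal alkyne under mild carbonate conditions, the added carbon being the one that ends as the C5 methyl group.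

Step 5
Reactants: 6 (4R)-4-methyl-10-phenyldec-1-yne
Product: 8 (4R)-2-bromo-4-methyl-10-phenyldec-1-ene, via bromoalkenylborane 7 (not isolated)
Conditions: B-bromo-9-BBN (1.2 equiv), CH2Cl2, 0 °C → rt; then AcOH, 0 °C → rt
Reagents that add atoms: B-bromo-9-borabicyclo[3.3.1]nonane, BrB1C2CCCC1CCC2
Why: Haloboration adds B–Br syn across the terminal alkyne with bromine on the internal carbon, and protonolysis of the alkenyl C–B bond by acetic acid then leaves the 2-bromo-1-alkene without touching the stereocentre.

Step 6
Reactants: 9 (R)-2-methylglycidol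
Product: 10 [(2S)-2-methyloxiran-2-yl]methyl 4-methylbenzenesulfonate
Conditions: TsCl, Et3N, DMAP (cat.), CH2Cl2, 0 °C
Reagents that add atoms: 4-methylbenzenesulfonyl chloride, Cc1ccc(cc1)S(Cl)(=O)=O
Why: O-Sulfonylation of the primary alcohol leaves the oxirane and the quaternary stereocentre intact, the change of descriptor from R to S being only a change of CIP ranking.

Step 7
Reactants: 8 (4R)-2-bromo-4-methyl-10-phenyldec-1-ene; 10 [(2S)-2-methyloxiran-2-yl]methyl 4-methylbenzenesulfonate
Product: 12 (2S,6R)-2-hydroxy-2,6-dimethyl-4-methylidene-12-phenyldodecyl 4-methylbenzenesulfonate, via alkenylmagnesium bromide 11 (not isolated)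
Conditions: Mg, I2 (cat.), THF, 40 °C; then CuI (10 mol%), 10 (1.2 equiv), THF, −40 → −20 °C; aq. NH4Cl
Reagents that add atoms: none
Why: Copper-catalysed Grignard opening of a glycidyl sulfonate takes place at the unsubstituted oxirane CH2 and not at the neopentyl-type CH2OTs, so C4–C5 is formed while the carbinol carbon (the later C3) keeps its configuration and the tosylate is saved for the next ring closure.

Step 8
Reactants: 12 (2S,6R)-2-hydroxy-2,6-dimethyl-4-methylidene-12-phenyldodecyl 4-methylbenzenesulfonate
Product: 14 (2S)-2-methyl-2-[(4R)-4-methyl-2-methylidene-10-phenyldecyl]oxetane, via epoxide 13 (not isolated)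
Conditions: Me3S(O)I (3 equiv), KOtBu (4 equiv), t-BuOH, rt → 70 °C
Reagents that add atoms: trimethylsulfoxonium iodide, C[S+](C)(C)=O.[I-]
Why: The tertiary alkoxide first displaces the tosylate (Williamson closure, 3-exo-tet), and dimethylsulfoxonium methylide then opens the oxirane at its CH2 and recloses with loss of DMSO (Corey–Chaykovsky-type ring expansion of an epoxide to an oxetane), which inserts C1 without breaking any bond at the stereocentre.

Step 9
Reactants: 14 (2S)-2-methyl-2-[(4R)-4-methyl-2-methylidene-10-phenyldecyl]oxetane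
Product: 15 (3R,7R)-3-hydroperoxy-3,7-dimethyl-5-methylidene-13-phenyltridecan-1-ol
Conditions: H2O2 (anhydrous ethereal solution, 10 equiv), TMSOTf (0.2 equiv), Et2O, −78 → 0 °C
Reagents that add atoms: hydrogen peroxide, OO
Why: In this Lewis acid-promoted perhydrolysis of a 2,2-disubstituted oxetane, H2O2 attacks the activated ring at its tertiary carbon from the side opposite the departing oxygen (SN2-like, inversion), which converts the (S)-oxetane carbon into the (3R)-hydroperoxide and releases the C1 hydroxyl.

Step 10
Reactants: 15 (3R,7R)-3-hydroperoxy-3,7-dimethyl-5-methylidene-13-phenyltridecan-1-ol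
Product: 16 2-[(3S,5S)-5-[(acetoxymercurio)methyl]-3-methyl-5-[(2R)-2-methyl-8-phenyloctyl]-1,2-dioxolan-3-yl]ethanol (expected together with its C5 epimer)
Conditions: Hg(OAc)2 (1.1 equiv), CH2Cl2, 0 °C → rt
Reagents that add atoms: mercury diacetate, CC(=O)O[Hg]OC(C)=O
Why: Hg(OAc)2 engages the exocyclic C5=CH2 bond as a bridged mercurinium ion (divalent mercury acting as a soft π-acid), and the terminal oxygen of the C3–OOH group attacks its tertiary terminus C5 anti to mercury, forming O1–C5 and leaving CH2HgOAc exocyclic. The closest known reaction type is cycloperoxymercuration of homoallylic hydroperoxides, the peroxide analogue of intramolecular oxymercuration. The 1,2-dioxolane closes in the 5-exo-trig mode. The new stereocentre C5 is governed only by 1,3-induction from C3 in an envelope-like transition state, and since both C5 substituents are CH2 groups of similar size little facial preference is expected, so the (5S) product is carried on with its C5 epimer and the two are parted by chromatography after step 11. The step needs Markovnikov regioselectivity, which the tertiary character of C5 secures, and chemoselectivity for OOH over the C1 hydroxyl, which rests on the α-effect nucleophilicity of the hydroperoxide and on the smaller ring (5-exo against 6-exo for the alcohol). C3 and C7 take no part and keep their configuration.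

Step 11
Reactants: 16 2-[(3S,5S)-5-[(acetoxymercurio)methyl]-3-methyl-5-[(2R)-2-methyl-8-phenyloctyl]-1,2-dioxolan-3-yl]ethanol
Product: 17 2-[(3S,5S)-3,5-dimethyl-5-[(2R)-2-methyl-8-phenyloctyl]-1,2-dioxolan-3-yl]ethanol
Conditions: NaBH4 (excess), 3 M aq. NaOH, CH2Cl2, 0 °C; SiO2 chromatography (removal of the C5 epimer)
Reagents that add atoms: none
Why: Hydridodemercuration is a radical chain in which the exocyclic β-peroxyalkyl radical should be quenched by hydrogen transfer faster than it can attack the ring O–O bond, and a dialkyl peroxide is inert to alkaline borohydride at 0 °C.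

Step 12
Reactants: 17 2-[(3S,5S)-3,5-dimethyl-5-[(2R)-2-methyl-8-phenyloctyl]-1,2-dioxolan-3-yl]ethanol
Product: 18 2-[(3R,5S)-3,5-dimethyl-5-[(2R)-2-methyl-8-phenyloctyl]-1,2-dioxolan-3-yl]acetic acid
Conditions: TEMPO (20 mol%), PhI(OAc)2 (2.5 equiv), MeCN/H2O (1:1), rt
Reagents that add atoms: water, O
Why: TEMPO/PhI(OAc)2 oxidation in aqueous acetonitrile takes the primary alcohol through the aldehyde hydrate to the acid under near-neutral conditions that a dialkyl peroxide tolerates (the descriptor at C3 changes from S to R by ranking only).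

Step 13
Reactants: 18 2-[(3R,5S)-3,5-dimethyl-5-[(2R)-2-methyl-8-phenyloctyl]-1,2-dioxolan-3-yl]acetic acid
Product: 19 methyl 2-[(3R,5S)-3,5-dimethyl-5-[(2R)-2-methyl-8-phenyloctyl]-1,2-dioxolan-3-yl]acetate (CNP0394871.1)
Conditions: TMSCHN2 (2 M in hexanes), toluene/MeOH (4:1), 0 °C
Reagents that add atoms: (trimethylsilyl)diazomethane, C[Si](C)(C)C=[N+]=[N-]
Why: O-Methylation of the carboxylic acid with (trimethylsilyl)diazomethane in the presence of methanol is neither basic nor strongly acidic, so the β-peroxy ester forms without retro-oxa-Michael opening of the dioxolane.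

**Compound list**

1 | (R)-citronellol, (3R)-3,7-dimethyloct-6-en-1-ol | OCC[C@H](C)CCC=C(C)C | starting material
2 | 4-phenylbut-1-ene | C=CCCc1ccccc1 | starting material
3 | (3R)-3-methyl-9-phenylnon-6-en-1-ol (E/Z mixture) | OCC[C@H](C)CCC=CCCc1ccccc1 | intermediate
4 | (3R)-3-methyl-9-phenylnonan-1-ol | OCC[C@H](C)CCCCCCc1ccccc1 | intermediate
5 | (3R)-3-methyl-9-phenylnonanal | O=CC[C@H](C)CCCCCCc1ccccc1 | intermediate
6 | (4R)-4-methyl-10-phenyldec-1-yne | C#CC[C@H](C)CCCCCCc1ccccc1 | intermediate
7 | 9-[(1Z,4R)-2-bromo-4-methyl-10-phenyldec-1-en-1-yl]-9-borabicyclo[3.3.1]nonane | Br/C(C[C@H](C)CCCCCCc1ccccc1)=C\B1C2CCCC1CCC2 | intermediate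
8 | (4R)-2-bromo-4-methyl-10-phenyldec-1-ene | C=C(Br)C[C@H](C)CCCCCCc1ccccc1 | intermediate
9 | (R)-2-methylglycidol, [(2R)-2-methyloxiran-2-yl]methanol | OC[C@]1(C)CO1 | starting material
10 | [(2S)-2-methyloxiran-2-yl]methyl 4-methylbenzenesulfonate | Cc1ccc(cc1)S(=O)(=O)OC[C@]1(C)CO1 | intermediate
11 | [(4R)-4-methyl-10-phenyldec-1-en-2-yl]magnesium bromide | Br[Mg]C(=C)C[C@H](C)CCCCCCc1ccccc1 | intermediate
12 | (2S,6R)-2-hydroxy-2,6-dimethyl-4-methylidene-12-phenyldodecyl 4-methylbenzenesulfonate | Cc1ccc(cc1)S(=O)(=O)OC[C@](O)(C)CC(=C)C[C@H](C)CCCCCCc1ccccc1 | intermediate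
13 | (2S)-2-methyl-2-[(4R)-4-methyl-2-methylidene-10-phenyldecyl]oxirane | C1[C@](O1)(C)CC(=C)C[C@H](C)CCCCCCc2ccccc2 | intermediate
14 | (2S)-2-methyl-2-[(4R)-4-methyl-2-methylidene-10-phenyldecyl]oxetane | O1CC[C@]1(C)CC(=C)C[C@H](C)CCCCCCc2ccccc2 | intermediate
15 | (3R,7R)-3-hydroperoxy-3,7-dimethyl-5-methylidene-13-phenyltridecan-1-ol | OCC[C@](C)(OO)CC(=C)C[C@H](C)CCCCCCc1ccccc1 | intermediate
16 | 2-[(3S,5S)-5-[(acetoxymercurio)methyl]-3-methyl-5-[(2R)-2-methyl-8-phenyloctyl]-1,2-dioxolan-3-yl]ethanol | OCC[C@@]1(C)C[C@](C[Hg]OC(C)=O)(C[C@H](C)CCCCCCc2ccccc2)OO1 | intermediate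
17 | 2-[(3S,5S)-3,5-dimethyl-5-[(2R)-2-methyl-8-phenyloctyl]-1,2-dioxolan-3-yl]ethanol | OCC[C@@]1(C)C[C@](C)(C[C@H](C)CCCCCCc2ccccc2)OO1 | intermediate
18 | 2-[(3R,5S)-3,5-dimethyl-5-[(2R)-2-methyl-8-phenyloctyl]-1,2-dioxolan-3-yl]acetic acid | OC(=O)C[C@@]1(C)C[C@](C)(C[C@H](C)CCCCCCc2ccccc2)OO1 | intermediate
19 | methyl 2-[(3R,5S)-3,5-dimethyl-5-[(2R)-2-methyl-8-phenyloctyl]-1,2-dioxolan-3-yl]acetate | COC(=O)C[C@@]1(C)C[C@](C)(C[C@H](C)CCCCCCc2ccccc2)OO1 | target

**Totals**

Total step count: 13. Longest linear sequence: 12 steps (steps 1–5 and 7–13, from (R)-citronellol).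

**Steps most likely to fail**

Step 10 (ring closure). The mercurinium ion may be intercepted by the free primary hydroxyl in a competing 6-exo closure, and the attack on the two alkene faces is expected to be poorly differentiated, so a large part of the material may go to the C5 epimer. The fallback sets out from 15 and comes back at 17. The primary hydroxyl is first blocked by lipase-catalysed transesterification (immobilised Candida antarctica lipase B, vinyl acetate, t-BuOMe, rt), which should leave the hindered tertiary OOH alone and give (3R,7R)-3-hydroperoxy-3,7-dimethyl-5-methylidene-13-phenyltridecyl acetate F1. Hg(OAc)2 in CH2Cl2 then closes the ring with no second oxygen nucleophile present, giving 2-[(3S,5S)-5-[(acetoxymercurio)methyl]-3-methyl-5-[(2R)-2-methyl-8-phenyloctyl]-1,2-dioxolan-3-yl]ethyl acetate F2. Alkaline NaBH4 gives 2-[(3S,5S)-3,5-dimethyl-5-[(2R)-2-methyl-8-phenyloctyl]-1,2-dioxolan-3-yl]ethyl acetate F3, and K2CO3 in MeOH removes the acetate to return 17. The facial selectivity at C5 is not improved by this detour and still has to be handled by chromatography.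

Step 9 (perhydrolysis of the oxetane). The activated oxetane may ionise to a tertiary cation, which would erode the inversion at C3 and could be captured by the homoallylic methylidene or lose a proton. The fallback sets out from 14 and comes back at 17, reversing the roles of the two ring carbons. Isayama–Mukaiyama hydroperoxysilylation of the methylidene (Co(acac)2 cat., O2, Et3SiH, EtOH, rt) gives triethyl{[(2S,4R)-2,4-dimethyl-1-[(2R)-2-methyloxetan-2-yl]-10-phenyldecan-2-yl]peroxy}silane F4 together with its epimer at the peroxy carbon. HF·pyridine in THF frees (2S,4R)-2,4-dimethyl-1-[(2R)-2-methyloxetan-2-yl]-10-phenyldecan-2-yl hydroperoxide F5 (the oxetane carbon reads R in F4 and F5 by ranking only; its geometry is that of 14). A catalytic Lewis acid (TMSOTf or Yb(OTf)3, CH2Cl2, −78 → 0 °C) then lets the hydroperoxide open the oxetane intramolecularly at its tertiary carbon (5-exo, inversion), which gives 17 after chromatographic removal of the C5 epimer. This detour bypasses 15 and 16, and with them the organomercurial and its radical reduction.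

Step 8 (one-pot epoxide closure and ring expansion). The ring expansion may stall at the epoxide, or base-induced side reactions (opening of the epoxide by tert-butoxide or iodide, migration of the alkene) may take over at the temperature the ylide needs. The fallback sets out from 12 and comes back at 14, building C1 as a hydroxymethyl group and closing the oxetane by etherification. K2CO3 in MeOH at rt closes 12 to epoxide 13, which is isolated. (Isopropoxydimethylsilyl)methylmagnesium chloride with CuI (10 mol%) in THF opens it at the CH2 to give (3S,7R)-1-[dimethyl(propan-2-yloxy)silyl]-3,7-dimethyl-5-methylidene-13-phenyltridecan-3-ol F6. Tamao oxidation (H2O2, KF, KHCO3, THF/MeOH) gives (3S,7R)-3,7-dimethyl-5-methylidene-13-phenyltridecane-1,3-diol F7. Selective sulfonylation of the primary hydroxyl (TsCl, Et3N, DMAP cat., CH2Cl2, 0 °C) gives (3S,7R)-3-hydroxy-3,7-dimethyl-5-methylidene-13-phenyltridecyl 4-methylbenzenesulfonate F8, and KOtBu in THF closes it to 14 by 4-exo-tet Williamson etherification with retention at the carbinol carbon.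

**Further compounds**

F1 | step 10 | (3R,7R)-3-hydroperoxy-3,7-dimethyl-5-methylidene-13-phenyltridecyl acetate | CC(=O)OCC[C@](C)(OO)CC(=C)C[C@H](C)CCCCCCc1ccccc1
F2 | step 10 | 2-[(3S,5S)-5-[(acetoxymercurio)methyl]-3-methyl-5-[(2R)-2-methyl-8-phenyloctyl]-1,2-dioxolan-3-yl]ethyl acetate | CC(=O)OCC[C@@]1(C)C[C@](C[Hg]OC(C)=O)(C[C@H](C)CCCCCCc2ccccc2)OO1
F3 | step 10 | 2-[(3S,5S)-3,5-dimethyl-5-[(2R)-2-methyl-8-phenyloctyl]-1,2-dioxolan-3-yl]ethyl acetate | CC(=O)OCC[C@@]1(C)C[C@](C)(C[C@H](C)CCCCCCc2ccccc2)OO1
F4 | step 9 | triethyl{[(2S,4R)-2,4-dimethyl-1-[(2R)-2-methyloxetan-2-yl]-10-phenyldecan-2-yl]peroxy}silane | O1CC[C@]1(C)C[C@](C)(C[C@H](C)CCCCCCc2ccccc2)OO[Si](CC)(CC)CC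
F5 | step 9 | (2S,4R)-2,4-dimethyl-1-[(2R)-2-methyloxetan-2-yl]-10-phenyldecan-2-yl hydroperoxide | O1CC[C@]1(C)C[C@](C)(C[C@H](C)CCCCCCc2ccccc2)OO
F6 | step 8 | (3S,7R)-1-[dimethyl(propan-2-yloxy)silyl]-3,7-dimethyl-5-methylidene-13-phenyltridecan-3-ol | CC(C)O[Si](C)(C)CC[C@](O)(C)CC(=C)C[C@H](C)CCCCCCc1ccccc1
F7 | step 8 | (3S,7R)-3,7-dimethyl-5-methylidene-13-phenyltridecane-1,3-diol | OCC[C@](O)(C)CC(=C)C[C@H](C)CCCCCCc1ccccc1
F8 | step 8 | (3S,7R)-3-hydroxy-3,7-dimethyl-5-methylidene-13-phenyltridecyl 4-methylbenzenesulfonate | Cc1ccc(cc1)S(=O)(=O)OCC[C@](O)(C)CC(=C)C[C@H](C)CCCCCCc1ccccc1
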